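## Retrosynthetic overview

1. Target 10 ⇒ enol-chalcone 9 by opening the dihydropyranone at O1–C2 (retro 6-endo oxa-Michael, the chalcone–flavanone isomerisation); this ring is formed last.
2. 9 ⇒ dienone 8 by retro intramolecular Diels–Alder; the tetrahydrofuran and bicyclo[2.2.2]octenone rings form together, and all four core stereocentres follow from the one quaternary C–O centre of 8.
3. 8 ⇒ achiral chalcone 6 + prenol 7 by enantioselective oxidative dearomatisation; the two C-methyl ring carbons of 6 are homotopic, so a single chiral λ3-iodane fixes the absolute configuration without any regiochemical issue.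
4. 6 ⇒ benzaldehyde 4 + acetophenone 3 (Claisen–Schmidt); 3 ⇒ phloracetophenone 1 + 2 MeI.
5. Ring order: aromatic ring (bought) → tetrahydrofuran + bicyclo[2.2.2]octenone in one flask → dihydropyranone.

Assumption 1: the presumed biogenesis is taken as C-methylated chalcone → oxidative dearomatisation with O-prenyl capture → intramolecular [4+2] → flavanone-type oxa-Michael closure.

Assumption 2: the sense of induction of the two chiral promoters is checked in a first run; the route is written for the λ3-iodane enantiomer (both are available from the lactates) that gives (6S)-8 and the thiourea pseudo-enantiomer that gives 10.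

Chiral oxidant of step 3 (a C2-symmetric trivalent-iodine reagent, preformed from the catalogue iodoarene with AcOOH/AcOH; the structure does not show its hand): [2,6-bis({1-oxo-1-[(2,4,6-trimethylphenyl)amino]propan-2-yl}oxy)phenyl]-λ3-iodanediyl diacetate, CC(=O)OI(OC(C)=O)c1c(OC(C)C(=O)Nc2c(C)cc(C)cc2C)cccc1OC(C)C(=O)Nc1c(C)cc(C)cc1C

## Route

Step 1
Reactants: 1 2,4,6-trihydroxyacetophenone
Product: 3 2,4,6-trihydroxy-3,5-dimethylacetophenone, via 3-methyl ketone 2 (not isolated)
Conditions: MeI (2.1 equiv), NaOMe (2.1 equiv), MeOH, 0 °C → rt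
Reagents that add atoms: iodomethane, CI
Why: Base-mediated C-methylation (SN2 on MeI) of the ambident phloroglucinol phenolate, which in protic MeOH alkylates at the two free ring carbons; two equivalents stop the sequence at the aromatic 3,5-dimethyl stage and no stereocentre is formed.

Step 2
Reactants: 3 2,4,6-trihydroxy-3,5-dimethylacetophenone; 4 benzaldehyde
Product: 6 (E)-1-(2,4,6-trihydroxy-3,5-dimethylphenyl)-3-phenylprop-2-en-1-one, via aldol adduct 5 (not isolated)
Conditions: KOH (50% aq, 10 equiv), EtOH, 0 °C → rt, 48 h; then 2 M HCl, 0 °C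
Reagents that add atoms: none
Why: Claisen–Schmidt condensation: aldol addition of the acetyl enolate to the non-enolisable aldehyde and E1cB dehydration give only the E-enone, and the polyphenolate stays ring-open in strong base so that cold acidification delivers the achiral chalcone.

Step 3
Reactants: 6 (E)-1-(2,4,6-trihydroxy-3,5-dimethylphenyl)-3-phenylprop-2-en-1-one; 7 3-methylbut-2-en-1-ol (prenol)
Product: 9 (1R,3S,6R,7R)-7,9-dihydroxy-1,3,10,10-tetramethyl-8-[(2E)-3-phenylprop-2-enoyl]-4-oxatricyclo[4.3.1.0(3,7)]dec-8-en-2-one, via prenyloxy dienone 8 (not isolated)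
Conditions: [2,6-bis({1-oxo-1-[(2,4,6-trimethylphenyl)amino]propan-2-yl}oxy)phenyl]-λ3-iodanediyl diacetate (1.1 equiv, used as whichever enantiomer delivers (6S)-8), 7 (10 equiv), 4 Å MS, CH2Cl2, −40 → 0 °C; then swap to PhMe, 80 °C
Reagents that add atoms: none
Why: Proposed new method: the phenol of 6 exchanges onto the chiral aryl-λ3-iodane and prenol attacks, SN2'-like with loss of the iodoarene, one of the two homotopic methyl-bearing ring carbons (the symmetry of 6 turns a regiochemical question into an enantiofacial one that the lactamide arms of the chosen enantiomer are expected to decide in favour of (6S)-8), after which the tethered prenyl alkene can reach only the diene face syn to its oxygen, so the intramolecular Diels–Alder reaction of this masked o-benzoquinone (bonds CH–C5 and CMe2–C2 of 8, the periselection that keeps the chelated acyl-enol conjugated) sets the other three core stereocentres from C6 alone; closest known chemistry is the chiral aryl-λ3-iodane oxidative dearomatisation of phenols with oxygen nucleophiles and the PhI(OAc)2/alkenol dearomatisation–intramolecular Diels–Alder sequence of masked o-benzoquinones.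

Step 4
Reactants: 9 (1R,3S,6R,7R)-7,9-dihydroxy-1,3,10,10-tetramethyl-8-[(2E)-3-phenylprop-2-enoyl]-4-oxatricyclo[4.3.1.0(3,7)]dec-8-en-2-one
Product: 10 CNP0322161.1, the (2S)-2-phenyl-2,3-dihydro-4H-pyran-4-one fused across C8=C9 (ring oxygen on C9) of the (1R,3S,6R,7R)-7-hydroxy-1,3,10,10-tetramethyl-4-oxatricyclo[4.3.1.0(3,7)]dec-8-en-2-one core
Conditions: 9-epi-quinine- or 9-epi-quinidine-derived N-[3,5-bis(trifluoromethyl)phenyl]thiourea (10 mol%, the pseudo-enantiomer that gives (2S)-10), PhMe, 25 °C
Reagents that add atoms: none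
Why: Proposed new method: the quinuclidine nitrogen deprotonates the acidic enol (not the tertiary alcohol) and the thiourea hydrogen-bonds the resulting diketonate/enone so that the enolate oxygen adds 6-endo to one face of the cinnamoyl β-carbon, giving C2 (S) under catalyst control because the remote core exerts no bias of its own and the weak base does not reopen the vinylogous ester; closest known chemistry is the cinchona thiourea catalysed intramolecular oxa-Michael route to flavanones and the base-mediated closure of cinnamoyl-1,3-dicarbonyl enols to 2-aryl-2,3-dihydropyran-4-ones.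

## Compound list

1 | 2,4,6-trihydroxyacetophenone (phloracetophenone) | CC(=O)c1c(O)cc(O)cc1O | starting material
2 | 2,4,6-trihydroxy-3-methylacetophenone | CC(=O)c1c(O)cc(O)c(C)c1O | intermediate
3 | 2,4,6-trihydroxy-3,5-dimethylacetophenone | CC(=O)c1c(O)c(C)c(O)c(C)c1O | intermediate
4 | benzaldehyde | O=Cc1ccccc1 | starting material
5 | 3-hydroxy-3-phenyl-1-(2,4,6-trihydroxy-3,5-dimethylphenyl)propan-1-one (racemic aldol adduct) | Cc1c(O)c(C)c(O)c(C(=O)CC(O)c2ccccc2)c1O | intermediate
6 | (E)-1-(2,4,6-trihydroxy-3,5-dimethylphenyl)-3-phenylprop-2-en-1-one (achiral chalcone) | Cc1c(O)c(C)c(O)c(C(=O)/C=C/c2ccccc2)c1O | intermediate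
7 | 3-methylbut-2-en-1-ol (prenol) | CC(C)=CCO | starting material
8 | (6S)-3,5-dihydroxy-2,6-dimethyl-6-[(3-methylbut-2-en-1-yl)oxy]-4-[(2E)-3-phenylprop-2-enoyl]cyclohexa-2,4-dien-1-one | CC(C)=CCO[C@]1(C)C(=O)C(C)=C(O)C(C(=O)/C=C/c2ccccc2)=C1O | intermediate
9 | (1R,3S,6R,7R)-7,9-dihydroxy-1,3,10,10-tetramethyl-8-[(2E)-3-phenylprop-2-enoyl]-4-oxatricyclo[4.3.1.0(3,7)]dec-8-en-2-one | CC1(C)[C@@H]2CO[C@]3(C)C(=O)[C@@]1(C)C(O)=C(C(=O)/C=C/c1ccccc1)[C@]23O | intermediate
10 | CNP0322161.1: (2S)-2-phenyl-2,3-dihydro-4H-pyran-4-one fused across C8=C9 of the (1R,3S,6R,7R)-7-hydroxy-1,3,10,10-tetramethyl-4-oxatricyclo[4.3.1.0(3,7)]dec-8-en-2-one core | CC1(C)[C@@H]2CO[C@]3(C)C(=O)[C@@]1(C)C1=C(C(=O)C[C@@H](c4ccccc4)O1)[C@]23O | target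

## Totals and risks

Total step count: 4. Longest linear sequence: 4 (1 → 3 → 6 → 9 → 10).

The three steps most likely to fail:

1. Step 3. An enantioselective intermolecular alkoxylative dearomatisation has no direct precedent. Acetate may compete with prenol for the ring carbon, the enantiomeric excess may be low, and the cycloaddition must follow the stated periselection. The fallback sets out from 6 and moves the source of absolute configuration to the last step. Treating 6 with PhI(OAc)2 and 7 (CH2Cl2, 0 °C; then PhMe, 80 °C) is the established achiral alkenol dearomatisation/intramolecular Diels–Alder sequence. It gives dienone 8 together with its mirror image, ent-dienone F1, and hence 9 together with ent-tricycle F2. The thiourea of step 4 then closes both with (S) configuration at C2: 9 gives 10, and F2 gives the (2S)-diastereomer with antipodal core F3. Because 10 and F3 are diastereomers they are separated on silica, and the route is rejoined at 10 (maximum 50%).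

2. Step 4. Closure of a β-diketone enol onto its own cinnamoyl group may have an unfavourable equilibrium, the tertiary alcohol may compete, and incomplete catalyst control would leave a separable C2 epimer. The fallback sets out from 6 and closes the pyranone at the aromatic stage, where the chalcone–flavanone isomerisation is favourable. A thiourea of the same pair (whichever leads to the 2S series) in PhMe, now with a phenol donor, gives (2S)-5,7-dihydroxy-6,8-dimethylflavanone F4, whose enantiomeric excess is raised by crystallisation. The λ3-iodane of step 3 (of the handedness required here) with 7 at −40 °C then gives the (2S,6S)-6-prenyloxy dienone F5, which on warming to 80 °C undergoes the same intramolecular Diels–Alder reaction and arrives directly at 10. The price is that alkoxylation must now choose C6 over C8, so isomers are removed by chromatography.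

3. Step 2. The unprotected triol can give a low yield, and the chalcone can partly cyclise to the racemic flavanone on acidification. The fallback sets out from 3 and uses protection. Chloromethyl methyl ether (MOMCl) and iPr2NEt in CH2Cl2 give 1-[2-hydroxy-4,6-bis(methoxymethoxy)-3,5-dimethylphenyl]ethanone F6. KOH/EtOH with 4 gives the bis-MOM chalcone F7 cleanly. Brief 3 M HCl/MeOH at rt removes both acetals and rejoins the route at 6.

## Further compounds

F1 | step 3 | (6R)-3,5-dihydroxy-2,6-dimethyl-6-[(3-methylbut-2-en-1-yl)oxy]-4-[(2E)-3-phenylprop-2-enoyl]cyclohexa-2,4-dien-1-one (ent-8) | CC(C)=CCO[C@@]1(C)C(=O)C(C)=C(O)C(C(=O)/C=C/c2ccccc2)=C1O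
F2 | step 3 | (1S,3R,6S,7S)-7,9-dihydroxy-1,3,10,10-tetramethyl-8-[(2E)-3-phenylprop-2-enoyl]-4-oxatricyclo[4.3.1.0(3,7)]dec-8-en-2-one (ent-9) | CC1(C)[C@H]2CO[C@@]3(C)C(=O)[C@]1(C)C(O)=C(C(=O)/C=C/c1ccccc1)[C@@]23O
F3 | step 3 | (2S)-2-phenyl-dihydropyranone on the (1S,3R,6S,7S) core (diastereomer of 10 with antipodal core) | CC1(C)[C@H]2CO[C@@]3(C)C(=O)[C@]1(C)C1=C(C(=O)C[C@@H](c4ccccc4)O1)[C@@]23O
F4 | step 4 | (2S)-5,7-dihydroxy-6,8-dimethyl-2-phenyl-2,3-dihydro-4H-chromen-4-one | O=C1C[C@@H](c2ccccc2)Oc2c(C)c(O)c(C)c(O)c12
F5 | step 4 | (2S,6S)-5-hydroxy-6,8-dimethyl-6-[(3-methylbut-2-en-1-yl)oxy]-2-phenyl-2,3-dihydro-4H-chromene-4,7(6H)-dione | CC(C)=CCO[C@]1(C)C(=O)C(C)=C2O[C@H](c3ccccc3)CC(=O)C2=C1O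
F6 | step 2 | 1-[2-hydroxy-4,6-bis(methoxymethoxy)-3,5-dimethylphenyl]ethanone | CC(=O)c1c(O)c(C)c(OCOC)c(C)c1OCOC
F7 | step 2 | (E)-1-[2-hydroxy-4,6-bis(methoxymethoxy)-3,5-dimethylphenyl]-3-phenylprop-2-en-1-one | COCOc1c(C)c(OCOC)c(C(=O)/C=C/c2ccccc2)c(O)c1C
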